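The γ-lactone (O1–C19(=O)–C17–C8–C7, briarane numbering) is taken apart so that its O–C(=O) unit is carbon dioxide. In the key step a copper-catalysed carboxylation joins CO2 carbon C19 to the alkenyl carbon C17 of a boronate, and the carboxylate just formed opens the terminal epoxide at C7 (5-exo, inversion), closing the lactone ring. It exploits the 1,3 relation of C17 and C7 across the oxygenated quaternary C8. The precursor is a small epoxy alkenylboronate from (R)-glycerate. The lactone is elaborated to an iododiene aldehyde, united with ring A (a cyclohexanone enolate) by aldol addition at C9–C10, and the ten-membered ring is closed by Nozaki–Hiyama–Kishi coupling at C2–C3.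

Key step: step 13

Remark: positions carry briarane numbers (C15 methyl on C1, C16 on C5, C18 methyl on C17, C19 lactone carbonyl, C20 methylene on C11, O1 the lactone ring oxygen); compounds 26 and 33 are taken as commercial.

Step 1
Reactants: 1 1,4-dioxaspiro[4.5]dec-6-en-8-one; 2 formaldehyde
Product: 3 7-(hydroxymethyl)-1,4-dioxaspiro[4.5]dec-6-en-8-one
Conditions: 37% aq. CH2O, DMAP (20 mol %), THF/H2O, rt
Reagents that add atoms: none
Why: Morita–Baylis–Hillman reaction, in which DMAP adds to the enone β-carbon, the enolate takes up formaldehyde at the α-carbon (later C1) and DMAP leaves again; no stereocentre is formed.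

Step 2
Reactants: 3 7-(hydroxymethyl)-1,4-dioxaspiro[4.5]dec-6-en-8-one
Product: 4 7-[(tert-butyldimethylsilyloxy)methyl]-1,4-dioxaspiro[4.5]dec-6-en-8-one
Conditions: TBSCl, imidazole, DMF, 0 °C to rt
Reagents that add atoms: tert-butyldimethylsilyl chloride, CC(C)(C)[Si](C)(C)Cl
Why: Standard silylation of the primary alcohol, which keeps the hydroxyl away from borane in the next step.

Step 3
Reactants: 4 7-[(tert-butyldimethylsilyloxy)methyl]-1,4-dioxaspiro[4.5]dec-6-en-8-one
Product: 5 (8S)-7-[(tert-butyldimethylsilyloxy)methyl]-1,4-dioxaspiro[4.5]dec-6-en-8-ol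
Conditions: (R)-2-methyl-CBS-oxazaborolidine (10 mol %), BH3·SMe2, THF, −30 °C; MeOH
Reagents that add atoms: none
Why: Corey–Bakshi–Shibata reduction of an α-substituted cyclohexenone, in which the substituted alkenyl carbon acts as the large group, so that the (R)-catalyst should give the (S)-alcohol (C14).

Step 4
Reactants: 5 (8S)-7-[(tert-butyldimethylsilyloxy)methyl]-1,4-dioxaspiro[4.5]dec-6-en-8-ol
Product: 6 (8S)-8-(tert-butyldimethylsilyloxy)-7-[(tert-butyldimethylsilyloxy)methyl]-1,4-dioxaspiro[4.5]dec-6-ene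
Conditions: TBSCl, imidazole, DMAP (cat.), DMF, 40 °C
Reagents that add atoms: tert-butyldimethylsilyl chloride, CC(C)(C)[Si](C)(C)Cl
Why: Silylation of the secondary allylic alcohol installs the bulky group that later steers the cuprate.

Step 5
Reactants: 6 (8S)-8-(tert-butyldimethylsilyloxy)-7-[(tert-butyldimethylsilyloxy)methyl]-1,4-dioxaspiro[4.5]dec-6-ene
Product: 7 (4S)-4-(tert-butyldimethylsilyloxy)-3-[(tert-butyldimethylsilyloxy)methyl]cyclohex-2-en-1-one
Conditions: PPTS (cat.), acetone/H2O (9:1), rt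
Reagents that add atoms: water, O
Why: Mild acid hydrolysis of the ketal unveils the C11 ketone in conjugation with the C10=C1 alkene, and both silyl ethers should survive PPTS.

Step 6
Reactants: 7 (4S)-4-(tert-butyldimethylsilyloxy)-3-[(tert-butyldimethylsilyloxy)methyl]cyclohex-2-en-1-one
Product: 8 (3S,4S)-4-(tert-butyldimethylsilyloxy)-3-[(tert-butyldimethylsilyloxy)methyl]-3-methyl-1-(trimethylsilyloxy)cyclohex-1-ene
Conditions: Me2CuLi, TMSCl, THF, −78 °C; Et3N, pH 7 work-up; used crude
Reagents that add atoms: lithium dimethylcuprate, [Li+].C[Cu-]C; chlorotrimethylsilane, C[Si](C)(C)Cl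
Why: Cuprate conjugate addition places the C15 methyl at C1 anti to the pseudoaxial C14 silyloxy group (quaternary C1 set), and TMSCl traps the enolate regiospecifically as the C10=C11 silyl enol ether.

Step 7
Reactants: 9 methyl (4R)-2,2-dimethyl-1,3-dioxolane-4-carboxylate; 10 ethynyltrimethylsilane
Product: 12 1-[(4R)-2,2-dimethyl-1,3-dioxolan-4-yl]-3-(trimethylsilyl)prop-2-yn-1-one, via lithium (trimethylsilyl)acetylide 11 (not isolated)
Conditions: n-BuLi, THF, −78 °C; BF3·OEt2; then 9, −78 °C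
Reagents that add atoms: none
Why: Acylation of an alkynyllithium–BF3 reagent by an ester stops at the ketone because the tetrahedral adduct is stable at −78 °C, and the C7 centre of the glycerate is kept.

Step 8
Reactants: 12 1-[(4R)-2,2-dimethyl-1,3-dioxolan-4-yl]-3-(trimethylsilyl)prop-2-yn-1-one; 13 vinylmagnesium bromide
Product: 14 (3S)-3-[(4R)-2,2-dimethyl-1,3-dioxolan-4-yl]-5-(trimethylsilyl)pent-1-en-4-yn-3-ol
Conditions: MgBr2·OEt2, CH2Cl2, −78 °C; vinylMgBr (THF)
Reagents that add atoms: none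
Why: Chelation-controlled Grignard addition, in which magnesium bridges the ketone oxygen and the C7 dioxolane oxygen and the vinyl group (later C9) enters from the face of H7, sets C8; the silyl group blocks 1,4-addition to the ynone.

Step 9
Reactants: 14 (3S)-3-[(4R)-2,2-dimethyl-1,3-dioxolan-4-yl]-5-(trimethylsilyl)pent-1-en-4-yn-3-ol
Product: 15 triethyl{[(3S)-3-[(4R)-2,2-dimethyl-1,3-dioxolan-4-yl]-5-(trimethylsilyl)pent-1-en-4-yn-3-yl]oxy}silane
Conditions: TESOTf, 2,6-lutidine, CH2Cl2, −78 to 0 °C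
Reagents that add atoms: triethylsilyl trifluoromethanesulfonate, CC[Si](CC)(CC)OS(=O)(=O)C(F)(F)F
Why: A silyl triflate silylates the tertiary alcohol, which later blocks a Payne shift and serves as a poor leaving group next to C17.

Step 10
Reactants: 15 triethyl{[(3S)-3-[(4R)-2,2-dimethyl-1,3-dioxolan-4-yl]-5-(trimethylsilyl)pent-1-en-4-yn-3-yl]oxy}silane
Product: 16 (2R,3S)-3-ethenyl-3-(triethylsilyloxy)-5-(trimethylsilyl)pent-4-yne-1,2-diol
Conditions: Zn(NO3)2·6H2O, MeCN, 50 °C
Reagents that add atoms: none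
Why: Mild Lewis-acid hydrolysis of a terminal acetonide, which the hindered tertiary silyl ether and the alkynylsilane should survive.

Step 11
Reactants: 16 (2R,3S)-3-ethenyl-3-(triethylsilyloxy)-5-(trimethylsilyl)pent-4-yne-1,2-diol
Product: 18 triethyl{[(3S)-3-[(2R)-oxiran-2-yl]pent-1-en-4-yn-3-yl]oxy}silane, via primary tosylate 17 (not isolated)
Conditions: TsCl, Et3N, Bu2SnO (2 mol %), CH2Cl2, 0 °C; then K2CO3, MeOH, rt
Reagents that add atoms: none
Why: Tin-catalysed tosylation is selective for the primary hydroxyl, and carbonate in methanol then closes the C6–C7 epoxide by Williamson substitution at C6 (C7 keeps its configuration) and removes the alkynyl silyl group.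

Step 12
Reactants: 18 triethyl{[(3S)-3-[(2R)-oxiran-2-yl]pent-1-en-4-yn-3-yl]oxy}silane; 19 bis(pinacolato)diboron
Product: 20 triethyl{[(3S)-3-[(2R)-oxiran-2-yl]-2-(4,4,5,5-tetramethyl-1,3,2-dioxaborolan-2-yl)penta-1,4-dien-3-yl]oxy}silane
Conditions: (SIMes)CuCl (5 mol %), NaOtBu (5 mol %), MeOH (2 equiv), THF, 0 °C to rt
Reagents that add atoms: none
Why: NHC–copper-catalysed protoboration of a terminal alkyne, in which an N-aryl carbene ligand and the propargylic oxygen direct boron to the internal carbon C17 and methanol protonates the C18–Cu bond.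

Step 13
Reactants: 20 triethyl{[(3S)-3-[(2R)-oxiran-2-yl]-2-(4,4,5,5-tetramethyl-1,3,2-dioxaborolan-2-yl)penta-1,4-dien-3-yl]oxy}silane; 21 carbon dioxide
Product: 23 (4S,5S)-4-ethenyl-5-(hydroxymethyl)-3-methylidene-4-(triethylsilyloxy)oxolan-2-one, via potassium carboxylate 22 (not isolated)
Conditions: (IPr)CuCl (5 mol %), KOtBu (1.1 equiv), CO2 (1 atm), THF, 70 °C; aq. NH4Cl
Reagents that add atoms: none
Why: tert-Butoxide activates the boronate, the alkenyl group moves from boron to copper and the C17–Cu bond inserts CO2, which forms C19–C17 and leaves the potassium carboxylate 22, whose oxygen then attacks the epoxide carbon C7 from the back, which forms O1–C7 and closes the lactone. The closest known reaction types are the NHC–copper-catalysed carboxylation of alkenylboronic esters with CO2 and the lactonisation of γ,δ-epoxy carboxylates. The five-membered ring (O1, C19, C17, C8, C7) closes in the 5-exo-tet mode, the breaking C7–O bond of the epoxide lying outside the new ring. C7 is set by SN2 inversion of the glycerate-derived epoxide centre, and C8 is untouched. The step needs attack at C7 over 6-endo attack at C6, which the shorter tether should secure, and it needs CO2 insertion to outrun β-elimination of the C8 silyloxy group from the alkenylcopper, which the poor leaving group and the CO2 atmosphere should secure; the silyl ether on O8 also blocks a Payne shift. The freed C6 alkoxide is held as its carbonate under CO2, which should suppress silyl migration and oxa-Michael addition, and gives the alcohol on work-up.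

Step 14
Reactants: 23 (4S,5S)-4-ethenyl-5-(hydroxymethyl)-3-methylidene-4-(triethylsilyloxy)oxolan-2-one
Product: 24 (3R,4S,5S)-4-ethenyl-5-(hydroxymethyl)-3-methyl-4-(triethylsilyloxy)oxolan-2-one
Conditions: NaBH4, MeOH, −20 °C
Reagents that add atoms: none
Why: Conjugate hydride reduction of the α-methylene lactone, after which methanol should protonate the enolate at C17 from the face that carries H7 and the vinyl group (opposite to the silyloxy group and the C7 side chain), placing the C18 methyl cis to O8 and leaving the isolated vinyl group untouched.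

Step 15
Reactants: 24 (3R,4S,5S)-4-ethenyl-5-(hydroxymethyl)-3-methyl-4-(triethylsilyloxy)oxolan-2-one
Product: 25 (2R,3S,4R)-3-ethenyl-4-methyl-5-oxo-3-(triethylsilyloxy)oxolane-2-carbaldehyde
Conditions: Dess–Martin periodinane, NaHCO3, CH2Cl2, 0 °C; used at once
Reagents that add atoms: none
Why: Dess–Martin oxidation under buffered conditions gives the C6 aldehyde without epimerising the adjacent C7 centre.

Step 16
Reactants: 26 (triphenylphosphoranylidene)acetaldehyde
Product: 28 2-bromo-2-(triphenylphosphoranylidene)acetaldehyde, via (1-bromo-2-oxoethyl)triphenylphosphonium bromide 27 (not isolated)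
Conditions: Br2, CH2Cl2, −78 °C; then Et3N, 0 °C
Reagents that add atoms: bromine, BrBr
Why: Electrophilic bromination of a stabilised ylide at carbon followed by deprotonation of the phosphonium salt gives the α-bromo ylide.

Step 17
Reactants: 25 (2R,3S,4R)-3-ethenyl-4-methyl-5-oxo-3-(triethylsilyloxy)oxolane-2-carbaldehyde; 28 2-bromo-2-(triphenylphosphoranylidene)acetaldehyde
Product: 29 (2Z)-2-bromo-3-[(2S,3S,4R)-3-ethenyl-4-methyl-5-oxo-3-(triethylsilyloxy)oxolan-2-yl]prop-2-enal
Conditions: toluene, 50 °C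
Reagents that add atoms: none
Why: Wittig olefination with a stabilised ylide forms C5=C6 with the formyl carbon (C16) trans and the bromine (the later C4 site) cis to C7, and the neutral conditions spare the C7 centre.

Step 18
Reactants: 29 (2Z)-2-bromo-3-[(2S,3S,4R)-3-ethenyl-4-methyl-5-oxo-3-(triethylsilyloxy)oxolan-2-yl]prop-2-enal
Product: 30 (3R,4S,5S)-5-[(1Z)-2-bromo-3-hydroxyprop-1-enyl]-4-ethenyl-3-methyl-4-(triethylsilyloxy)oxolan-2-one
Conditions: NaBH4, CeCl3·7H2O, MeOH, −40 °C
Reagents that add atoms: none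
Why: Luche 1,2-reduction of the enal gives the C16 allylic alcohol and leaves the lactone alone.

Step 19
Reactants: 30 (3R,4S,5S)-5-[(1Z)-2-bromo-3-hydroxyprop-1-enyl]-4-ethenyl-3-methyl-4-(triethylsilyloxy)oxolan-2-one
Product: 32 (2S,3S,4R)-2-[(1Z)-2-bromo-3-hydroxyprop-1-enyl]-4-methyl-5-oxo-3-(triethylsilyloxy)oxolane-3-carbaldehyde, via ozonide 31 (not isolated)
Conditions: O3, CH2Cl2, −78 °C (stopped when 30 is consumed); then Me2S, −78 °C to rt
Reagents that add atoms: ozone, [O-][O+]=O
Why: Ozonolysis should cleave the monosubstituted vinyl group much faster than the electron-poor bromoalkene and gives the C9 aldehyde, which has no α-hydrogen.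

Step 20
Reactants: 33 hexamethylditin; 34 acetylene
Product: 35 (Z)-1,2-bis(trimethylstannyl)ethene
Conditions: Pd(PPh3)4 (2 mol %), dioxane, 60 °C
Reagents that add atoms: none
Why: Palladium-catalysed syn addition of the Sn–Sn bond across acetylene gives the Z isomer.

Step 21
Reactants: 32 (2S,3S,4R)-2-[(1Z)-2-bromo-3-hydroxyprop-1-enyl]-4-methyl-5-oxo-3-(triethylsilyloxy)oxolane-3-carbaldehyde; 35 (Z)-1,2-bis(trimethylstannyl)ethene
Product: 36 (2S,3S,4R)-2-[(1E,3Z)-2-(hydroxymethyl)-4-(trimethylstannyl)buta-1,3-dienyl]-4-methyl-5-oxo-3-(triethylsilyloxy)oxolane-3-carbaldehyde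
Conditions: 35 (3 equiv), Pd2(dba)3 (5 mol %), AsPh3 (20 mol %), NMP, 50 °C; used crude
Reagents that add atoms: none
Why: Stille coupling proceeds with retention at both alkenyl partners, so C4 enters cis to C7 at C5 and the C3=C4 bond stays Z; the excess of 35 favours mono-coupling.

Step 22
Reactants: 36 (2S,3S,4R)-2-[(1E,3Z)-2-(hydroxymethyl)-4-(trimethylstannyl)buta-1,3-dienyl]-4-methyl-5-oxo-3-(triethylsilyloxy)oxolane-3-carbaldehyde
Product: 37 (2S,3S,4R)-2-[(1E,3Z)-2-(hydroxymethyl)-4-iodobuta-1,3-dienyl]-4-methyl-5-oxo-3-(triethylsilyloxy)oxolane-3-carbaldehyde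
Conditions: I2, CH2Cl2, 0 °C
Reagents that add atoms: iodine, II
Why: Iododestannylation replaces tin by iodine at C3 with retention of the Z geometry.

Step 23
Reactants: 37 (2S,3S,4R)-2-[(1E,3Z)-2-(hydroxymethyl)-4-iodobuta-1,3-dienyl]-4-methyl-5-oxo-3-(triethylsilyloxy)oxolane-3-carbaldehyde
Product: 38 (2S,3S,4R)-2-[(1E,3Z)-2-(acetoxymethyl)-4-iodobuta-1,3-dienyl]-4-methyl-5-oxo-3-(triethylsilyloxy)oxolane-3-carbaldehyde
Conditions: Ac2O, pyridine, CH2Cl2, 0 °C
Reagents that add atoms: acetic anhydride, CC(=O)OC(C)=O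
Why: Acetylation of the primary allylic alcohol installs the final C16 acetate after all palladium steps, and the non-enolisable aldehyde is not affected.

Step 24
Reactants: 8 (3S,4S)-4-(tert-butyldimethylsilyloxy)-3-[(tert-butyldimethylsilyloxy)methyl]-3-methyl-1-(trimethylsilyloxy)cyclohex-1-ene; 38 (2S,3S,4R)-2-[(1E,3Z)-2-(acetoxymethyl)-4-iodobuta-1,3-dienyl]-4-methyl-5-oxo-3-(triethylsilyloxy)oxolane-3-carbaldehyde
Product: 41 seco-briarane β-hydroxy ketone (C9 alcohol; C11 ketone; C2 and C14 TBS ethers; C8 TES ether; C16 acetate; 3Z alkenyl iodide; stereocentres as in the target), via lithium enolate 39 (not isolated), via titanium enolate 40 (not isolated)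
Conditions: 8 (1.5 equiv), MeLi, THF, 0 °C; ClTi(OiPr)3, −78 °C; then 38, −78 to −40 °C; aq. NH4Cl
Reagents that add atoms: none
Why: Aldol addition of a regiodefined triisopropoxytitanium enolate (from the silyl enol ether by Si–Li–Ti exchange), which is aldehyde-selective and syn-selective for cyclic enolates; the aldehyde should approach C10 anti to the pseudoaxial C14 silyloxy group (C9 trans to C2), and the syn mode then fixes C9.

Step 25
Reactants: 41 seco-briarane β-hydroxy ketone
Product: 42 C11-methylidene analogue of 41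
Conditions: Zn, CH2Br2, TiCl4, THF/CH2Cl2, 0 °C to rt
Reagents that add atoms: dibromomethane, BrCBr
Why: Lombardo methylenation converts the hindered, enolisable C11 ketone into the C11=C20 alkene under non-basic conditions that spare the lactone, the acetate and the C10 centre.

Step 26
Reactants: 42 C11-methylidene analogue of 41
Product: 43 C9 acetate of 42
Conditions: Ac2O, pyridine, DMAP (cat.), CH2Cl2, rt
Reagents that add atoms: acetic anhydride, CC(=O)OC(C)=O
Why: Acetylation installs the final C9 acetate, which also keeps O9 from forming a lactol with the later C2 aldehyde.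

Step 27
Reactants: 43 C9 acetate of 42
Product: 44 C2/C8/C14 triol of 43
Conditions: HF·pyridine, pyridine, THF, 0 °C to rt
Reagents that add atoms: none
Why: Buffered fluoride removes the two TBS ethers and the TES ether while the acetates, the lactone and the alkenyl iodide should remain.

Step 28
Reactants: 44 C2/C8/C14 triol of 43
Product: 45 C2 aldehyde of 44
Conditions: TEMPO (20 mol %), PhI(OAc)2, CH2Cl2, rt
Reagents that add atoms: none
Why: Oxoammonium oxidation is selective for the primary C2 alcohol over the secondary C14 and tertiary C8 alcohols.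

Step 29
Reactants: 45 C2 aldehyde of 44
Product: 46 2,14-di-O-deacetyl target (ten-membered ring closed; 2S)
Conditions: CrCl2 (15 equiv), NiCl2 (1 mol %), degassed DMSO, rt, 0.002 M
Reagents that add atoms: none
Why: Nozaki–Hiyama–Kishi coupling, in which nickel activates the C3–I bond, chromium takes over the alkenyl group with retention of the Z geometry and adds it to the C2 aldehyde to close the ten-membered ring; the C2 configuration depends on the ring conformation imposed by the trans-fused ring A and the lactone and is expected, not assured, to be 2S.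

Step 30
Reactants: 46 2,14-di-O-deacetyl target
Product: 47 CNP0269068.1 (target)
Conditions: Ac2O, pyridine, DMAP (cat.), CH2Cl2, 0 °C to rt
Reagents that add atoms: acetic anhydride, CC(=O)OC(C)=O
Why: Acetylation of the two secondary alcohols (C2 and C14) should leave the hindered tertiary C8 hydroxyl free.

Compound list
1 | 1,4-dioxaspiro[4.5]dec-6-en-8-one | O=C1C=CC2(CC1)OCCO2 | starting material
2 | formaldehyde | C=O | starting material
3 | 7-(hydroxymethyl)-1,4-dioxaspiro[4.5]dec-6-en-8-one | OCC1=CC2(CCC1=O)OCCO2 | intermediate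
4 | 7-[(tert-butyldimethylsilyloxy)methyl]-1,4-dioxaspiro[4.5]dec-6-en-8-one | CC(C)(C)[Si](C)(C)OCC1=CC2(CCC1=O)OCCO2 | intermediate
5 | (8S)-7-[(tert-butyldimethylsilyloxy)methyl]-1,4-dioxaspiro[4.5]dec-6-en-8-ol | CC(C)(C)[Si](C)(C)OCC1=CC2(CC[C@@H]1O)OCCO2 | intermediate
6 | (8S)-8-(tert-butyldimethylsilyloxy)-7-[(tert-butyldimethylsilyloxy)methyl]-1,4-dioxaspiro[4.5]dec-6-ene | CC(C)(C)[Si](C)(C)OCC1=CC2(CC[C@@H]1O[Si](C)(C)C(C)(C)C)OCCO2 | intermediate
7 | (4S)-4-(tert-butyldimethylsilyloxy)-3-[(tert-butyldimethylsilyloxy)methyl]cyclohex-2-en-1-one | CC(C)(C)[Si](C)(C)OCC1=CC(=O)CC[C@@H]1O[Si](C)(C)C(C)(C)C | intermediate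
8 | (3S,4S)-4-(tert-butyldimethylsilyloxy)-3-[(tert-butyldimethylsilyloxy)methyl]-3-methyl-1-(trimethylsilyloxy)cyclohex-1-ene (methyl trans to the C4 silyloxy group) | C[Si](C)(C)OC1=C[C@@](C)(CO[Si](C)(C)C(C)(C)C)[C@@H](O[Si](C)(C)C(C)(C)C)CC1 | intermediate
9 | methyl (4R)-2,2-dimethyl-1,3-dioxolane-4-carboxylate | COC(=O)[C@H]1COC(C)(C)O1 | starting material
10 | ethynyltrimethylsilane | C#C[Si](C)(C)C | starting material
11 | lithium (trimethylsilyl)acetylide | [Li]C#C[Si](C)(C)C | intermediate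
12 | 1-[(4R)-2,2-dimethyl-1,3-dioxolan-4-yl]-3-(trimethylsilyl)prop-2-yn-1-one | C[Si](C)(C)C#CC(=O)[C@H]1COC(C)(C)O1 | intermediate
13 | vinylmagnesium bromide | C=C[Mg]Br | starting material
14 | (3S)-3-[(4R)-2,2-dimethyl-1,3-dioxolan-4-yl]-5-(trimethylsilyl)pent-1-en-4-yn-3-ol | C[Si](C)(C)C#C[C@@](O)(C=C)[C@H]1COC(C)(C)O1 | intermediate
15 | triethyl{[(3S)-3-[(4R)-2,2-dimethyl-1,3-dioxolan-4-yl]-5-(trimethylsilyl)pent-1-en-4-yn-3-yl]oxy}silane | C[Si](C)(C)C#C[C@@](O[Si](CC)(CC)CC)(C=C)[C@H]1COC(C)(C)O1 | intermediate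
16 | (2R,3S)-3-ethenyl-3-(triethylsilyloxy)-5-(trimethylsilyl)pent-4-yne-1,2-diol | C[Si](C)(C)C#C[C@@](O[Si](CC)(CC)CC)(C=C)[C@H](O)CO | intermediate
17 | primary tosylate of 16: (2R,3S)-3-ethenyl-2-hydroxy-3-(triethylsilyloxy)-5-(trimethylsilyl)pent-4-ynyl 4-methylbenzenesulfonate | C[Si](C)(C)C#C[C@@](O[Si](CC)(CC)CC)(C=C)[C@H](O)COS(=O)(=O)c1ccc(C)cc1 | intermediate
18 | triethyl{[(3S)-3-[(2R)-oxiran-2-yl]pent-1-en-4-yn-3-yl]oxy}silane | C#C[C@@](O[Si](CC)(CC)CC)(C=C)[C@H]1CO1 | intermediate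
19 | bis(pinacolato)diboron | CC1(C)OB(OC1(C)C)B1OC(C)(C)C(C)(C)O1 | starting material
20 | triethyl{[(3S)-3-[(2R)-oxiran-2-yl]-2-(4,4,5,5-tetramethyl-1,3,2-dioxaborolan-2-yl)penta-1,4-dien-3-yl]oxy}silane | C=C(B1OC(C)(C)C(C)(C)O1)[C@@](O[Si](CC)(CC)CC)(C=C)[C@H]1CO1 | intermediate
21 | carbon dioxide | O=C=O | starting material
22 | potassium (3S)-2-methylidene-3-[(2R)-oxiran-2-yl]-3-(triethylsilyloxy)pent-4-enoate | [K+].[O-]C(=O)C(=C)[C@@](O[Si](CC)(CC)CC)(C=C)[C@H]1CO1 | intermediate
23 | (4S,5S)-4-ethenyl-5-(hydroxymethyl)-3-methylidene-4-(triethylsilyloxy)oxolan-2-one | OC[C@@H]1OC(=O)C(=C)[C@@]1(O[Si](CC)(CC)CC)C=C | intermediate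
24 | (3R,4S,5S)-4-ethenyl-5-(hydroxymethyl)-3-methyl-4-(triethylsilyloxy)oxolan-2-one | OC[C@@H]1OC(=O)[C@H](C)[C@@]1(O[Si](CC)(CC)CC)C=C | intermediate
25 | (2R,3S,4R)-3-ethenyl-4-methyl-5-oxo-3-(triethylsilyloxy)oxolane-2-carbaldehyde | O=C[C@@H]1OC(=O)[C@H](C)[C@@]1(O[Si](CC)(CC)CC)C=C | intermediate
26 | (triphenylphosphoranylidene)acetaldehyde | O=CC=P(c1ccccc1)(c1ccccc1)c1ccccc1 | starting material
27 | (1-bromo-2-oxoethyl)triphenylphosphonium bromide | [Br-].O=CC(Br)[P+](c1ccccc1)(c1ccccc1)c1ccccc1 | intermediate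
28 | 2-bromo-2-(triphenylphosphoranylidene)acetaldehyde | O=CC(Br)=P(c1ccccc1)(c1ccccc1)c1ccccc1 | intermediate
29 | (2Z)-2-bromo-3-[(2S,3S,4R)-3-ethenyl-4-methyl-5-oxo-3-(triethylsilyloxy)oxolan-2-yl]prop-2-enal | O=C/C(Br)=C/[C@@H]1OC(=O)[C@H](C)[C@@]1(O[Si](CC)(CC)CC)C=C | intermediate
30 | (3R,4S,5S)-5-[(1Z)-2-bromo-3-hydroxyprop-1-enyl]-4-ethenyl-3-methyl-4-(triethylsilyloxy)oxolan-2-one | OC/C(Br)=C/[C@@H]1OC(=O)[C@H](C)[C@@]1(O[Si](CC)(CC)CC)C=C | intermediate
31 | ozonide of 30: (3R,4S,5S)-5-[(1Z)-2-bromo-3-hydroxyprop-1-enyl]-3-methyl-4-(triethylsilyloxy)-4-(1,2,4-trioxolan-3-yl)oxolan-2-one | OC/C(Br)=C/[C@@H]1OC(=O)[C@H](C)[C@@]1(O[Si](CC)(CC)CC)C1OCOO1 | intermediate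
32 | (2S,3S,4R)-2-[(1Z)-2-bromo-3-hydroxyprop-1-enyl]-4-methyl-5-oxo-3-(triethylsilyloxy)oxolane-3-carbaldehyde | OC/C(Br)=C/[C@@H]1OC(=O)[C@H](C)[C@@]1(O[Si](CC)(CC)CC)C=O | intermediate
33 | hexamethylditin | C[Sn](C)(C)[Sn](C)(C)C | starting material
34 | acetylene | C#C | starting material
35 | (Z)-1,2-bis(trimethylstannyl)ethene | C[Sn](C)(C)/C=C\[Sn](C)(C)C | intermediate
36 | (2S,3S,4R)-2-[(1E,3Z)-2-(hydroxymethyl)-4-(trimethylstannyl)buta-1,3-dienyl]-4-methyl-5-oxo-3-(triethylsilyloxy)oxolane-3-carbaldehyde | C[Sn](C)(C)/C=C\C(CO)=C/[C@@H]1OC(=O)[C@H](C)[C@@]1(O[Si](CC)(CC)CC)C=O | intermediate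
37 | (2S,3S,4R)-2-[(1E,3Z)-2-(hydroxymethyl)-4-iodobuta-1,3-dienyl]-4-methyl-5-oxo-3-(triethylsilyloxy)oxolane-3-carbaldehyde | I/C=C\C(CO)=C/[C@@H]1OC(=O)[C@H](C)[C@@]1(O[Si](CC)(CC)CC)C=O | intermediate
38 | (2S,3S,4R)-2-[(1E,3Z)-2-(acetoxymethyl)-4-iodobuta-1,3-dienyl]-4-methyl-5-oxo-3-(triethylsilyloxy)oxolane-3-carbaldehyde | I/C=C\C(COC(C)=O)=C/[C@@H]1OC(=O)[C@H](C)[C@@]1(O[Si](CC)(CC)CC)C=O | intermediate
39 | lithium enolate of ring A: lithium (3S,4S)-4-(tert-butyldimethylsilyloxy)-3-[(tert-butyldimethylsilyloxy)methyl]-3-methylcyclohex-1-en-1-olate | [Li]OC1=C[C@@](C)(CO[Si](C)(C)C(C)(C)C)[C@@H](O[Si](C)(C)C(C)(C)C)CC1 | intermediate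
40 | titanium enolate of ring A: triisopropoxytitanium (3S,4S)-4-(tert-butyldimethylsilyloxy)-3-[(tert-butyldimethylsilyloxy)methyl]-3-methylcyclohex-1-en-1-olate | CC(C)O[Ti](OC(C)C)(OC(C)C)OC1=C[C@@](C)(CO[Si](C)(C)C(C)(C)C)[C@@H](O[Si](C)(C)C(C)(C)C)CC1 | intermediate
41 | seco-briarane β-hydroxy ketone (C9 alcohol; C11 ketone; C2 and C14 TBS ethers; C8 TES ether; C16 acetate; 3Z alkenyl iodide; stereocentres as in the target) | O=C1CC[C@H](O[Si](C)(C)C(C)(C)C)[C@](C)(CO[Si](C)(C)C(C)(C)C)[C@H]1[C@H](O)[C@]2(O[Si](CC)(CC)CC)[C@@H](C)C(=O)O[C@H]2/C=C(COC(C)=O)\C=C/I | intermediate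
42 | C11-methylidene analogue of 41 | C=C1CC[C@H](O[Si](C)(C)C(C)(C)C)[C@](C)(CO[Si](C)(C)C(C)(C)C)[C@H]1[C@H](O)[C@]2(O[Si](CC)(CC)CC)[C@@H](C)C(=O)O[C@H]2/C=C(COC(C)=O)\C=C/I | intermediate
43 | C9 acetate of 42 | C=C1CC[C@H](O[Si](C)(C)C(C)(C)C)[C@](C)(CO[Si](C)(C)C(C)(C)C)[C@H]1[C@H](OC(C)=O)[C@]2(O[Si](CC)(CC)CC)[C@@H](C)C(=O)O[C@H]2/C=C(COC(C)=O)\C=C/I | intermediate
44 | C2/C8/C14 triol of 43 | C=C1CC[C@H](O)[C@](C)(CO)[C@H]1[C@H](OC(C)=O)[C@]2(O)[C@@H](C)C(=O)O[C@H]2/C=C(COC(C)=O)\C=C/I | intermediate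
45 | C2 aldehyde of 44 | C=C1CC[C@H](O)[C@](C)(C=O)[C@H]1[C@H](OC(C)=O)[C@]2(O)[C@@H](C)C(=O)O[C@H]2/C=C(COC(C)=O)\C=C/I | intermediate
46 | 2,14-di-O-deacetyl target (ten-membered ring closed; 2S) | C=C1CC[C@H](O)[C@]2(C)[C@@H](O)/C=C\C(COC(C)=O)=C/[C@@H]3OC(=O)[C@H](C)[C@@]3(O)[C@@H](OC(C)=O)[C@@H]12 | intermediate
47 | CNP0269068.1: (1R,2S,3Z,5E,7S,8S,9S,10S,14S,17R)-2,9,14,16-tetraacetoxy-8-hydroxybriara-3,5,11(20)-triene 19,7-lactone | C=C1CC[C@H](OC(C)=O)[C@]2(C)[C@@H](OC(C)=O)/C=C\C(COC(C)=O)=C/[C@@H]3OC(=O)[C@H](C)[C@@]3(O)[C@@H](OC(C)=O)[C@@H]12 | target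

Total step count: 30 steps.
Longest linear sequence: 22 steps (9 to 47 through steps 7–15, 17–19 and 21–30).

Steps most likely to fail

1. Step 13 (key step). What may go wrong: β-elimination of the C8 silyloxy group from the alkenylcopper before CO2 insertion, opening of the epoxide by tert-butoxide, closure at C6 instead of C7, or silyl migration to the freed C6 alkoxide. Fallback: the route sets out from 18, whose alkyne is hydrostannylated at the internal carbon (Bu3SnH, Mo(CO)3(CNtBu)3 cat., THF, 55 °C) to give the alkenylstannane analogue of 20 with SnBu3 in place of the boronate F1. Tin–lithium exchange (MeLi, THF, −78 °C), a CO2 quench at −78 °C and warming let the lithium carboxylate open the epoxide at C7 in the same pot. This replaces the catalytic copper cycle by a stoichiometric alkenyllithium carboxylation and comes back to the route at 23.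

2. Step 24. What may go wrong: poor facial selectivity at C10 and C9 when two hindered, chiral partners meet, slow addition, and retro-aldol or proton transfer from the adduct.

3. Step 29. What may go wrong: poor facial selectivity at the C2 aldehyde during ring closure, and oligomerisation in competition with closure of the strained ten-membered ring. Fallback: the route sets out from 46 obtained as a C2 epimer or mixture; MnO2 (CH2Cl2, rt) oxidises only the dienylic C2 alcohol to the C2 ketone analogue of 46 F2. A Corey–Bakshi–Shibata reduction of F2 (2-methyl-CBS-oxazaborolidine of the enantiomer that delivers hydride to the required face, BH3·SMe2, −30 °C) sets C2 under reagent control and comes back to the route at 46.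

Further compounds
F1 | step 13 | alkenylstannane analogue of 20 (tributylstannyl on C17 in place of the boronate) | C=C([Sn](CCCC)(CCCC)CCCC)[C@@](O[Si](CC)(CC)CC)(C=C)[C@H]1CO1
F2 | step 29 | C2 ketone analogue of 46 | C=C1CC[C@H](O)[C@]2(C)C(=O)/C=C\C(COC(C)=O)=C/[C@@H]3OC(=O)[C@H](C)[C@@]3(O)[C@@H](OC(C)=O)[C@@H]12
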